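**Plan**

- Retrosynthesis: the C8 butanoate and the 3‑O‑benzyl and 5‑O‑methyl masks come off first. Ring A is then cut at C5–C6, C7–C8 and C8–C8a into a pyranonyl methoxycarbene complex of zerovalent chromium, methoxyacetylene and one CO.
- Enabling feature: ring A carries oxygen at C5 and C8 in a 1,4 relationship, with the C7 methoxy beside C8 and the C6 hydrogen beside C5. A methoxycarbene carbon (C5), a terminal alkoxyalkyne (C6–H, C7–OMe) and one CO (C8–OH) assemble exactly this pattern across the C4a=C8a double bond of a preformed ring C.
- The carbene is cut at its Cr=C bond to an acid chloride and Na2Cr(CO)5. Ring C is cut at C2–C3 and O1–C8a (flavone numbering) to benzoyl chloride and the enaminone of ethyl 4‑(benzyloxy)‑3‑oxobutanoate.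
- Forward order: ring C (steps 1–2), carboxyl to carbene (steps 3–5), methoxyacetylene (step 6), ring A by benzannulation (step 7), butyrylation (step 8), unmasking (step 9).
- Stereochemistry: the target has no stereocentre and no stereogenic double bond, so nothing has to be controlled.

Key step: step 7

Remark: enaminone 3 and diketone 5 are drawn without double-bond geometry or tautomer preference because these forms interconvert and both lead to 6; 5 is present in the flask as its lithium enolate.

**Route**

Step 1
Reactants: 1 ethyl 4-(benzyloxy)-3-oxobutanoate; 2 N,N-dimethylformamide dimethyl acetal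
Product: 3 ethyl 4-(benzyloxy)-2-[(dimethylamino)methylidene]-3-oxobutanoate
Conditions: toluene, 25 → 50 °C
Reagents that add atoms: none
Why: Amide-acetal condensation (enaminone formation) at the doubly activated C2 methylene of the β-keto ester, which is far more acidic than the CH2OBn group, so only C2 should be aminomethylenated.

Step 2
Reactants: 3 ethyl 4-(benzyloxy)-2-[(dimethylamino)methylidene]-3-oxobutanoate; 4 benzoyl chloride
Product: 6 ethyl 5-(benzyloxy)-4-oxo-6-phenyl-4H-pyran-3-carboxylate, via C-benzoylated enaminone 5 (not isolated)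
Conditions: LiN(SiMe3)2 (2.5 equiv), THF, −78 °C; then 2 M HCl, Et2O, 0 → 25 °C
Reagents that add atoms: none
Why: With C2 blocked as the vinylogous amide, LiN(SiMe3)2 enolises the remaining α-CH2, a Claisen-type C-benzoylation gives diketone 5, and on acidification the enol oxygen of the new benzoyl group adds to the enamine carbon and expels dimethylamine (conjugate addition–elimination), the established enaminone/acid chloride route to 4-pyranones.

Step 3
Reactants: 6 ethyl 5-(benzyloxy)-4-oxo-6-phenyl-4H-pyran-3-carboxylate
Product: 7 5-(benzyloxy)-4-oxo-6-phenyl-4H-pyran-3-carboxylic acid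
Conditions: Me3SnOH (4 equiv), 1,2-dichloroethane, 80 °C; then 1 M HCl wash
Reagents that add atoms: trimethyltin hydroxide, C[Sn](C)(C)O
Why: Me3SnOH-mediated ester hydrolysis, in which the tin hydroxide binds the β-keto ester chelate and transfers hydroxide to the ester under nearly neutral conditions, should spare the pyranone C2 position that free hydroxide would attack and leave the benzyl ether intact.

Step 4
Reactants: 7 5-(benzyloxy)-4-oxo-6-phenyl-4H-pyran-3-carboxylic acid
Product: 8 5-(benzyloxy)-4-oxo-6-phenyl-4H-pyran-3-carbonyl chloride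
Conditions: (COCl)2 (1.3 equiv), DMF (cat.), CH2Cl2, 0 → 25 °C; evaporate, use crude
Reagents that add atoms: oxalyl chloride, O=C(Cl)C(=O)Cl
Why: Vilsmeier-catalysed conversion of a carboxylic acid into its chloride with oxalyl chloride, routine for 4-oxopyran- and chromene-3-carboxylic acids, gives only gaseous by-products, so the crude chloride can be used directly.

Step 5
Reactants: 8 5-(benzyloxy)-4-oxo-6-phenyl-4H-pyran-3-carbonyl chloride; 9 hexacarbonylchromium Cr(CO)6
Product: 12 pentacarbonyl{[5-(benzyloxy)-4-oxo-6-phenyl-4H-pyran-3-yl](methoxy)methylidene}chromium, via Na2Cr(CO)5 10 (not isolated), via sodium acylchromate 11 (not isolated)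
Conditions: Cr(CO)6, NaC10H8 (sodium naphthalenide, 2 equiv), THF, −78 °C; then 8, −78 → 0 °C; then Me3OBF4 (1.0 equiv), CH2Cl2, −40 → 0 °C
Reagents that add atoms: trimethyloxonium tetrafluoroborate, C[O+](C)C.F[B-](F)(F)F
Why: Semmelhack–Hegedus carbene synthesis, in which the pentacarbonylchromate dianion from reduced Cr(CO)6 is acylated at the acid chloride (the most electrophilic carbon of 8) and one equivalent of Me3OBF4 at low temperature methylates the anionic acylate oxygen faster than the neutral pyranone carbonyl, should give the methoxycarbene of zerovalent chromium without metallating the pyranone ring, where a 5-lithio species would risk ring opening by β-elimination.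

Step 6
Reactants: 13 chloroacetaldehyde dimethyl acetal
Product: 15 methoxyacetylene, via sodium methoxyacetylide 14 (not isolated)
Conditions: NaNH2 (3 equiv), liquid NH3, −33 °C; evaporate NH3; saturated aq. NaCl, −70 → 0 °C; distil into THF at −78 °C
Reagents that add atoms: none
Why: Twofold base-induced elimination (loss of methanol, then of HCl) with NaNH2 in liquid ammonia, the standard preparative route to alkoxyacetylenes, holds the product as its sodium acetylide until brine protonates it, and the volatile alkyne is distilled into cold THF for immediate use.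

Step 7
Reactants: 12 pentacarbonyl{[5-(benzyloxy)-4-oxo-6-phenyl-4H-pyran-3-yl](methoxy)methylidene}chromium; 15 methoxyacetylene
Product: 17 3-(benzyloxy)-8-hydroxy-5,7-dimethoxy-2-phenyl-4H-chromen-4-one, via dienyl(methoxy)carbene complex 16 (not isolated)
Conditions: 15 (1.5 equiv), THF, −20 → 45 °C, sealed tube, dark; then CO (1 atm), visible light, 25 °C
Reagents that add atoms: none
Why: The nucleophilic, unsubstituted carbon of the ynol ether attacks the electrophilic carbene carbon and the alkyne inserts into the Cr=C bond (C5–C6) to give dienyl(methoxy)carbene 16, a CO ligand then inserts at the new carbene carbon to give a chromium-bound dienylketene (C7–C8), and this closes onto the pyranone C–H carbon (C8–C8a) and tautomerises to the phenol. The closest known reaction is the Dötz benzannulation of alkenyl(alkoxy)carbene chromium complexes with terminal alkynes; because the inserted ynol ether leaves a methoxy-stabilised carbene that may insert CO only reluctantly in the dark, the sequence is completed with visible light under CO, the known photochemical benzannulation of dienylcarbene complexes, and the CO atmosphere returns the metal as Cr(CO)6 and releases the free phenol. Ring A is closed by 6π electrocyclisation of the dienylketene to a six-membered carbocycle, and no stereocentre is formed. The step needs alkyne regiocontrol, which is secured twice over: the polarisation of methoxyacetylene and the smaller size of its CH terminus both place that carbon on the carbene carbon, so the alkyne methoxy should end at C7 beside the CO-derived C8 and the carbene methoxy at C5. The pyranone C=C is the only alkenyl arm available and its hydrogen allows aromatisation, the push-pull character of 16 lets its double-bond isomers interconvert so that the cyclisable E isomer is drained, and the C8 hydroxyl emerges as the only unprotected oxygen, ready for the butanoate.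

Step 8
Reactants: 17 3-(benzyloxy)-8-hydroxy-5,7-dimethoxy-2-phenyl-4H-chromen-4-one; 18 butanoic anhydride
Product: 19 3-(benzyloxy)-5,7-dimethoxy-4-oxo-2-phenyl-4H-chromen-8-yl butanoate
Conditions: Et3N, DMAP (cat.), CH2Cl2, 0 → 25 °C
Reagents that add atoms: none
Why: DMAP-catalysed acyl transfer (nucleophilic catalysis) should esterify the only free hydroxyl of 17, the C8 phenol created by the benzannulation, since every other oxygen is etherified.

Step 9
Reactants: 19 3-(benzyloxy)-5,7-dimethoxy-4-oxo-2-phenyl-4H-chromen-8-yl butanoate
Product: 20 3,5-dihydroxy-7-methoxy-4-oxo-2-phenyl-4H-chromen-8-yl butanoate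
Conditions: BCl3 (4 equiv), C6HMe5 (3 equiv), CH2Cl2, −78 → 0 °C; then H2O
Reagents that add atoms: none
Why: BCl3-mediated ether cleavage should remove the benzyl ether, with pentamethylbenzene trapping the benzyl cation so that the electron-rich C6 is not benzylated, and chelation of boron between the C4 carbonyl and the peri oxygen should direct demethylation to C5 only, while the non-chelated 7-methyl ether and the aryl butanoate survive at or below 0 °C.

**Compound list**

1 | ethyl 4-(benzyloxy)-3-oxobutanoate | CCOC(=O)CC(=O)COCc1ccccc1 | starting material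
2 | N,N-dimethylformamide dimethyl acetal | COC(OC)N(C)C | starting material
3 | ethyl 4-(benzyloxy)-2-[(dimethylamino)methylidene]-3-oxobutanoate | CCOC(=O)C(=CN(C)C)C(=O)COCc1ccccc1 | intermediate
4 | benzoyl chloride | O=C(Cl)c1ccccc1 | starting material
5 | ethyl 4-(benzyloxy)-2-[(dimethylamino)methylidene]-3,5-dioxo-5-phenylpentanoate | CCOC(=O)C(=CN(C)C)C(=O)C(OCc1ccccc1)C(=O)c1ccccc1 | intermediate
6 | ethyl 5-(benzyloxy)-4-oxo-6-phenyl-4H-pyran-3-carboxylate | CCOC(=O)c1coc(-c2ccccc2)c(OCc2ccccc2)c1=O | intermediate
7 | 5-(benzyloxy)-4-oxo-6-phenyl-4H-pyran-3-carboxylic acid | O=C(O)c1coc(-c2ccccc2)c(OCc2ccccc2)c1=O | intermediate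
8 | 5-(benzyloxy)-4-oxo-6-phenyl-4H-pyran-3-carbonyl chloride | O=C(Cl)c1coc(-c2ccccc2)c(OCc2ccccc2)c1=O | intermediate
9 | hexacarbonylchromium Cr(CO)6 | O=C=[Cr](=C=O)(=C=O)(=C=O)(=C=O)=C=O | starting material
10 | disodium pentacarbonylchromate Na2Cr(CO)5 | O=C=[Cr-2](=C=O)(=C=O)(=C=O)=C=O.[Na+].[Na+] | intermediate
11 | sodium pentacarbonyl[5-(benzyloxy)-4-oxo-6-phenyl-4H-pyran-3-carbonyl]chromate | O=C(c1coc(-c2ccccc2)c(OCc2ccccc2)c1=O)[Cr-](=C=O)(=C=O)(=C=O)(=C=O)=C=O.[Na+] | intermediate
12 | pentacarbonyl{[5-(benzyloxy)-4-oxo-6-phenyl-4H-pyran-3-yl](methoxy)methylidene}chromium | COC(c1coc(-c2ccccc2)c(OCc2ccccc2)c1=O)=[Cr](=C=O)(=C=O)(=C=O)(=C=O)=C=O | intermediate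
13 | chloroacetaldehyde dimethyl acetal | COC(CCl)OC | starting material
14 | sodium methoxyacetylide | [Na+].[C-]#COC | intermediate
15 | methoxyacetylene | COC#C | intermediate
16 | pentacarbonyl{(2E)-3-[5-(benzyloxy)-4-oxo-6-phenyl-4H-pyran-3-yl]-1,3-dimethoxyprop-2-en-1-ylidene}chromium | COC(/C=C(/OC)c1coc(-c2ccccc2)c(OCc2ccccc2)c1=O)=[Cr](=C=O)(=C=O)(=C=O)(=C=O)=C=O | intermediate
17 | 3-(benzyloxy)-8-hydroxy-5,7-dimethoxy-2-phenyl-4H-chromen-4-one | COc1cc(OC)c2c(=O)c(OCc3ccccc3)c(-c3ccccc3)oc2c1O | intermediate
18 | butanoic anhydride | CCCC(=O)OC(=O)CCC | starting material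
19 | 3-(benzyloxy)-5,7-dimethoxy-4-oxo-2-phenyl-4H-chromen-8-yl butanoate | CCCC(=O)Oc1c(OC)cc(OC)c2c(=O)c(OCc3ccccc3)c(-c3ccccc3)oc12 | intermediate
20 | 3,5-dihydroxy-7-methoxy-4-oxo-2-phenyl-4H-chromen-8-yl butanoate | CCCC(=O)Oc1c(OC)cc(O)c2c(=O)c(O)c(-c3ccccc3)oc12 | target

**Step count**

Total step count: 9. Longest linear sequence: 8 steps (steps 1–5, then 7–9); step 6 is a one-step side branch.

**Steps most likely to fail**

Step 7. After the alkyne has inserted, the methoxy-stabilised carbene may take up further methoxyacetylene (oligomerisation) or close a five-membered ring without CO uptake, so that CO insertion and six-membered closure do not take place. The fallback sets out from carbene 12 and keeps the benzannulation but uses an alkyne with an acceptor substituent that cannot stabilise the inserted carbene. Ethynylboronic acid pinacol ester in THF at 45 °C, with the same CO/light work-up, should place boron beside the new hydroxyl and give 3-(benzyloxy)-8-hydroxy-5-methoxy-2-phenyl-7-(4,4,5,5-tetramethyl-1,3,2-dioxaborolan-2-yl)-4H-chromen-4-one F1. Oxidation of the C–B bond with NaBO3·4H2O in THF/H2O should give 3-(benzyloxy)-7,8-dihydroxy-5-methoxy-2-phenyl-4H-chromen-4-one F2. One equivalent of MeI with K2CO3 in DMF should methylate the more acidic 7-hydroxyl, which is conjugated to the C4 carbonyl, and the sequence comes back to the route at 17.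

Step 5. Electron transfer from the chromate dianion to the electron-poor pyranone, or its conjugate addition at the unsubstituted ring carbon, may compete with substitution at the acid chloride. The fallback sets out from acid 7 and follows the classical organolithium route to the carbene. Protodecarboxylation (Cu2O, 1,10-phenanthroline, NMP/quinoline, 170 °C) should give 3-(benzyloxy)-2-phenyl-4H-pyran-4-one F3, and iodination with N-iodosuccinimide and catalytic CF3CO2H should give 3-(benzyloxy)-5-iodo-2-phenyl-4H-pyran-4-one F4. Iodine–lithium exchange with t-BuLi (2 equiv) in THF/Et2O at −100 °C should give 3-(benzyloxy)-5-lithio-2-phenyl-4H-pyran-4-one F5, which is transferred at once onto Cr(CO)6 (9) to give lithium pentacarbonyl[5-(benzyloxy)-4-oxo-6-phenyl-4H-pyran-3-carbonyl]chromate F6. Methylation with Me3OBF4 brings the sequence back to the route at 12.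

Step 9. Lewis-acid cleavage of two ethers at once may be unselective, with loss of the 7-methyl ether or solvolysis of the butanoate alongside the intended cleavages. The fallback sets out from 19 and separates the two tasks. Hydrogenolysis (H2, Pd/C, EtOAc, 25 °C) should remove only the benzyl group under neutral conditions and give 3-hydroxy-5,7-dimethoxy-4-oxo-2-phenyl-4H-chromen-8-yl butanoate F7. The Lewis acid then only has to perform the chelation-directed demethylation at C5 (BCl3, 1.5 equiv, CH2Cl2, −78 → −20 °C), and the sequence comes back to the route at 20.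

**Further compounds**

F1 | step 7 | 3-(benzyloxy)-8-hydroxy-5-methoxy-2-phenyl-7-(4,4,5,5-tetramethyl-1,3,2-dioxaborolan-2-yl)-4H-chromen-4-one | COc1cc(B2OC(C)(C)C(C)(C)O2)c(O)c2oc(-c3ccccc3)c(OCc3ccccc3)c(=O)c12
F2 | step 7 | 3-(benzyloxy)-7,8-dihydroxy-5-methoxy-2-phenyl-4H-chromen-4-one | COc1cc(O)c(O)c2oc(-c3ccccc3)c(OCc3ccccc3)c(=O)c12
F3 | step 5 | 3-(benzyloxy)-2-phenyl-4H-pyran-4-one | O=c1ccoc(-c2ccccc2)c1OCc1ccccc1
F4 | step 5 | 3-(benzyloxy)-5-iodo-2-phenyl-4H-pyran-4-one | O=c1c(I)coc(-c2ccccc2)c1OCc1ccccc1
F5 | step 5 | 3-(benzyloxy)-5-lithio-2-phenyl-4H-pyran-4-one | [Li]c1coc(-c2ccccc2)c(OCc2ccccc2)c1=O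
F6 | step 5 | lithium pentacarbonyl[5-(benzyloxy)-4-oxo-6-phenyl-4H-pyran-3-carbonyl]chromate | O=C(c1coc(-c2ccccc2)c(OCc2ccccc2)c1=O)[Cr-](=C=O)(=C=O)(=C=O)(=C=O)=C=O.[Li+]
F7 | step 9 | 3-hydroxy-5,7-dimethoxy-4-oxo-2-phenyl-4H-chromen-8-yl butanoate | CCCC(=O)Oc1c(OC)cc(OC)c2c(=O)c(O)c(-c3ccccc3)oc12
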